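**Plan**

1. The retrosynthesis cuts, in this order: the enone Cα=Cβ bond (Claisen–Schmidt), the ring-A C1′–C(=O) bond, then at the lavandulyl stereocentre C2″ the bond to the isopropenyl carbon and the C1″–C2″ bond, and last the C3′–C1″ bond.
2. Forward, the side chain is grown outwards from C3′ of resorcinol bis-MOM ether by three successive 1,2-shifts from boron to carbon: aryl → C1″H2 (step 2), benzylic C1″ → C2″ (step 4), C2″ → isopropenyl carbon (step 5). Acetylation at C1′, aldol condensation with protected salicylaldehyde and MOM removal finish the chalcone.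
3. The only stereocentre, C2″ (S), comes from a (+)-sparteine-mediated enantiotopic α-deprotonation of an achiral homoprenyl carbamate. It is relayed by retention (borylation), inversion (1,2-shift) and retention (Zweifel olefination); no lavandulol building block is used.
4. Enabling feature: C2″ is a CH whose three other substituents are all carbon (C1″H2 bound to ring A, C3″H2 of the prenyl arm, the isopropenyl carbon). It therefore maps onto the α-carbon of a primary O-alkyl carbamate (C2″–O), onto which two carbon groups are delivered in turn through boron.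
5. C3′ lies between the oxygens at C2′ and C4′ of ring A, which fixes the site of the first metalation. The resulting 2-substituted resorcinol ether has equivalent C4/C6 positions, so the later acetylation has no regiochemical choice.
6. The (E)-enone geometry is set thermodynamically in the condensation step.

Key step: step 4

Remark: the stereocentre of the SMILES is read as (S) (CIP order isopropenyl > CH2Ar > CH2CH=CMe2 > H). Ring A is numbered C1′–C6′ and the hexenyl chain C1″–C5″. (+)-Sparteine, 2-(bromomethyl)-4,4,5,5-tetramethyl-1,3,2-dioxaborolane and 4-methylpent-3-en-1-ol are taken as commercial.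

**Route**

Step 1
Reactants: 1 resorcinol
Product: 2 1,3-bis(methoxymethoxy)benzene
Conditions: MOMCl, i-Pr2NEt, CH2Cl2, 0 °C to rt
Reagents that add atoms: chloromethyl methyl ether, COCCl
Why: O-Alkylation of both phenols (acetal formation) installs two base-stable, ortho-directing OMOM groups that flank C2 of the ring.

Step 2
Reactants: 2 1,3-bis(methoxymethoxy)benzene
Product: 5 2-{[2,6-bis(methoxymethoxy)phenyl]methyl}-4,4,5,5-tetramethyl-1,3,2-dioxaborolane, via aryllithium 3 (not isolated), via bromomethyl boronate complex 4 (not isolated)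
Conditions: n-BuLi, THF, 0 °C to rt; then BrCH2Bpin, −78 °C to rt
Reagents that add atoms: 2-(bromomethyl)-4,4,5,5-tetramethyl-1,3,2-dioxaborolane, BrCB1OC(C)(C)C(C)(C)O1
Why: Directed ortho-metalation occurs at C2 between the two OMOM groups, and the aryllithium adds to boron to give an ate complex whose aryl group undergoes a 1,2-shift with loss of bromide (Matteson-type homologation), forming the C3′–C1″ bond.

Step 3
Reactants: 6 4-methylpent-3-en-1-ol
Product: 7 4-methylpent-3-en-1-yl N,N-di(propan-2-yl)carbamate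
Conditions: i-Pr2NCOCl, Et3N, CH2Cl2, reflux
Reagents that add atoms: N,N-diisopropylcarbamoyl chloride, CC(C)N(C(C)C)C(=O)Cl
Why: Carbamoylation of the primary alcohol gives the O-alkyl carbamate needed for carbamate-directed α-lithiation.

Step 4
Reactants: 7 4-methylpent-3-en-1-yl N,N-di(propan-2-yl)carbamate; 5 2-{[2,6-bis(methoxymethoxy)phenyl]methyl}-4,4,5,5-tetramethyl-1,3,2-dioxaborolane
Product: 10 2-{(2S)-1-[2,6-bis(methoxymethoxy)phenyl]-5-methylhex-4-en-2-yl}-4,4,5,5-tetramethyl-1,3,2-dioxaborolane, via lithiated carbamate 8 (not isolated), via carbamoyloxy boronate complex 9 (not isolated)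
Conditions: s-BuLi, (+)-sparteine, Et2O, −78 °C, 5 h; then 5, −78 °C, 1 h; then reflux, 12 h
Reagents that add atoms: none
Why: The s-BuLi·(+)-sparteine complex, pre-coordinated to the carbamate carbonyl, should remove the pro-R hydrogen at C2″ to give the configurationally stable (R)-lithiated carbamate 8, which is borylated by 5 with retention to give boronate 9; on warming, the benzylic C1″H2 group migrates from boron to C2″ anti-periplanar to the departing carbamate (1,2-metallate rearrangement, inversion at C2″), creating the C1″–C2″ bond and the (S)-configured C–B centre. The closest known reaction type is the lithiation–borylation of primary O-alkyl carbamates with pinacol boronic esters, a reagent-controlled Matteson-type homologation. No ring is closed. The new stereocentre C2″ is controlled by the chiral diamine in the enantiotopic deprotonation and is then relayed stereospecifically (retention, then inversion). The step needs α-lithiation in preference to allylic deprotonation at C3″, which the complex-induced proximity effect of the carbamate carbonyl at −78 °C should secure. It also needs migration of the benzyl group rather than a pinacol oxygen, which the higher migratory aptitude of the carbon ligand and its anti-periplanar alignment with the C–O bond in the tetracoordinate boronate should secure.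

Step 5
Reactants: 10 2-{(2S)-1-[2,6-bis(methoxymethoxy)phenyl]-5-methylhex-4-en-2-yl}-4,4,5,5-tetramethyl-1,3,2-dioxaborolane
Product: 13 1,3-bis(methoxymethoxy)-2-[(2S)-5-methyl-2-(prop-1-en-2-yl)hex-4-en-1-yl]benzene, via alkenyl boronate complex 11 (not isolated), via iodoalkyl boronic ester 12 (not isolated)
Conditions: CH2=C(CH3)Li (from 2-bromopropene, t-BuLi), THF, −78 to 0 °C; I2, MeOH, −78 °C; NaOMe, MeOH, −78 °C to rt
Reagents that add atoms: isopropenyllithium, [Li]C(C)=C (prepared in the flask from 2-bromopropene, C=C(C)Br)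
Why: Zweifel olefination: the alkenyllithium adds to boron, iodination of the electron-rich alkenyl boronate triggers a stereoretentive 1,2-shift of the secondary alkyl group from boron to the alkene carbon, and methoxide-induced anti β-elimination of boron and iodide releases the isopropenyl group, so C2″ keeps its configuration.

Step 6
Reactants: 13 1,3-bis(methoxymethoxy)-2-[(2S)-5-methyl-2-(prop-1-en-2-yl)hex-4-en-1-yl]benzene
Product: 16 1-{2,4-bis(methoxymethoxy)-3-[(2S)-5-methyl-2-(prop-1-en-2-yl)hex-4-en-1-yl]phenyl}ethan-1-one, via aryllithium 14 (not isolated), via tetrahedral adduct 15 (not isolated)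
Conditions: n-BuLi, TMEDA, THF, 0 °C; then MeC(O)N(OMe)Me, −78 °C to rt; H2O
Reagents that add atoms: N-methoxy-N-methylacetamide, CC(=O)N(C)OC
Why: Directed ortho-metalation next to an OMOM group (C4 and C6 of the 2-substituted resorcinol ether are equivalent, so only one ketone can form) is followed by acylation with a Weinreb amide, whose chelated tetrahedral adduct prevents over-addition.

Step 7
Reactants: 17 salicylaldehyde
Product: 18 2-(methoxymethoxy)benzaldehyde
Conditions: MOMCl, i-Pr2NEt, CH2Cl2, 0 °C to rt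
Reagents that add atoms: chloromethyl methyl ether, COCCl
Why: O-Alkylation masks the phenol so that the aldehyde is not deactivated as a phenoxide in the base-mediated condensation.

Step 8
Reactants: 16 1-{2,4-bis(methoxymethoxy)-3-[(2S)-5-methyl-2-(prop-1-en-2-yl)hex-4-en-1-yl]phenyl}ethan-1-one; 18 2-(methoxymethoxy)benzaldehyde
Product: 20 (2E)-1-{2,4-bis(methoxymethoxy)-3-[(2S)-5-methyl-2-(prop-1-en-2-yl)hex-4-en-1-yl]phenyl}-3-[2-(methoxymethoxy)phenyl]prop-2-en-1-one, via aldol adduct 19 (not isolated)
Conditions: KOH, EtOH/H2O, rt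
Reagents that add atoms: none
Why: Claisen–Schmidt condensation: the ketone enolate adds to the non-enolisable aldehyde and E1cB dehydration of the aldol gives the thermodynamically favoured (E)-enone, while the remote, non-acidic C2″ is untouched.

Step 9
Reactants: 20 (2E)-1-{2,4-bis(methoxymethoxy)-3-[(2S)-5-methyl-2-(prop-1-en-2-yl)hex-4-en-1-yl]phenyl}-3-[2-(methoxymethoxy)phenyl]prop-2-en-1-one
Product: 21 (2E)-1-{2,4-dihydroxy-3-[(2S)-5-methyl-2-(prop-1-en-2-yl)hex-4-en-1-yl]phenyl}-3-(2-hydroxyphenyl)prop-2-en-1-one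
Conditions: 3 M aq. HCl, MeOH, rt to 40 °C, dark
Reagents that add atoms: none
Why: Acid-catalysed acetal cleavage of the three aryl MOM ethers in methanol, under conditions mild enough to leave the isopropenyl and prenyl alkenes and the enone intact, should give the free triphenol.

**Compound list**

1 | resorcinol | Oc1cccc(O)c1 | starting material
2 | 1,3-bis(methoxymethoxy)benzene | COCOc1cccc(OCOC)c1 | intermediate
3 | [2,6-bis(methoxymethoxy)phenyl]lithium | [Li]c1c(OCOC)cccc1OCOC | intermediate
4 | lithium (bromomethyl)[2,6-bis(methoxymethoxy)phenyl](pinacolato)borate | [Li+].BrC[B-]1(OC(C)(C)C(C)(C)O1)c1c(OCOC)cccc1OCOC | intermediate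
5 | 2-{[2,6-bis(methoxymethoxy)phenyl]methyl}-4,4,5,5-tetramethyl-1,3,2-dioxaborolane | COCOc1cccc(OCOC)c1CB1OC(C)(C)C(C)(C)O1 | intermediate
6 | 4-methylpent-3-en-1-ol | CC(C)=CCCO | starting material
7 | 4-methylpent-3-en-1-yl N,N-di(propan-2-yl)carbamate | CC(C)=CCCOC(=O)N(C(C)C)C(C)C | intermediate
8 | [(1R)-1-{[di(propan-2-yl)carbamoyl]oxy}-4-methylpent-3-en-1-yl]lithium, (+)-sparteine complex (diamine omitted from SMILES) | [Li][C@@H](OC(=O)N(C(C)C)C(C)C)CC=C(C)C | intermediate
9 | lithium {[2,6-bis(methoxymethoxy)phenyl]methyl}[(1R)-1-{[di(propan-2-yl)carbamoyl]oxy}-4-methylpent-3-en-1-yl](pinacolato)borate | [Li+].CC1(C)O[B-](Cc2c(OCOC)cccc2OCOC)(OC1(C)C)[C@@H](OC(=O)N(C(C)C)C(C)C)CC=C(C)C | intermediate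
10 | 2-{(2S)-1-[2,6-bis(methoxymethoxy)phenyl]-5-methylhex-4-en-2-yl}-4,4,5,5-tetramethyl-1,3,2-dioxaborolane | CC1(C)OB(OC1(C)C)[C@@H](CC=C(C)C)Cc1c(OCOC)cccc1OCOC | intermediate
11 | lithium {(2S)-1-[2,6-bis(methoxymethoxy)phenyl]-5-methylhex-4-en-2-yl}(prop-1-en-2-yl)(pinacolato)borate | [Li+].C=C(C)[B-]1(OC(C)(C)C(C)(C)O1)[C@@H](CC=C(C)C)Cc1c(OCOC)cccc1OCOC | intermediate
12 | 2-[(3S)-3-{[2,6-bis(methoxymethoxy)phenyl]methyl}-1-iodo-2,6-dimethylhept-5-en-2-yl]-4,4,5,5-tetramethyl-1,3,2-dioxaborolane (either configuration at C2) | ICC(C)(B1OC(C)(C)C(C)(C)O1)[C@@H](CC=C(C)C)Cc1c(OCOC)cccc1OCOC | intermediate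
13 | 1,3-bis(methoxymethoxy)-2-[(2S)-5-methyl-2-(prop-1-en-2-yl)hex-4-en-1-yl]benzene | C=C(C)[C@@H](CC=C(C)C)Cc1c(OCOC)cccc1OCOC | intermediate
14 | {2,4-bis(methoxymethoxy)-3-[(2S)-5-methyl-2-(prop-1-en-2-yl)hex-4-en-1-yl]phenyl}lithium | C=C(C)[C@@H](CC=C(C)C)Cc1c(OCOC)ccc([Li])c1OCOC | intermediate
15 | lithium 1-{2,4-bis(methoxymethoxy)-3-[(2S)-5-methyl-2-(prop-1-en-2-yl)hex-4-en-1-yl]phenyl}-1-[methoxy(methyl)amino]ethan-1-olate (either configuration at the hemiaminal carbon) | C=C(C)[C@@H](CC=C(C)C)Cc1c(OCOC)ccc(C(C)(O[Li])N(C)OC)c1OCOC | intermediate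
16 | 1-{2,4-bis(methoxymethoxy)-3-[(2S)-5-methyl-2-(prop-1-en-2-yl)hex-4-en-1-yl]phenyl}ethan-1-one | C=C(C)[C@@H](CC=C(C)C)Cc1c(OCOC)ccc(C(C)=O)c1OCOC | intermediate
17 | salicylaldehyde | O=Cc1ccccc1O | starting material
18 | 2-(methoxymethoxy)benzaldehyde | COCOc1ccccc1C=O | intermediate
19 | 1-{2,4-bis(methoxymethoxy)-3-[(2S)-5-methyl-2-(prop-1-en-2-yl)hex-4-en-1-yl]phenyl}-3-hydroxy-3-[2-(methoxymethoxy)phenyl]propan-1-one (either configuration at the carbinol carbon) | C=C(C)[C@@H](CC=C(C)C)Cc1c(OCOC)ccc(C(=O)CC(O)c2ccccc2OCOC)c1OCOC | intermediate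
20 | (2E)-1-{2,4-bis(methoxymethoxy)-3-[(2S)-5-methyl-2-(prop-1-en-2-yl)hex-4-en-1-yl]phenyl}-3-[2-(methoxymethoxy)phenyl]prop-2-en-1-one | C=C(C)[C@@H](CC=C(C)C)Cc1c(OCOC)ccc(C(=O)/C=C/c2ccccc2OCOC)c1OCOC | intermediate
21 | (2E)-1-{2,4-dihydroxy-3-[(2S)-5-methyl-2-(prop-1-en-2-yl)hex-4-en-1-yl]phenyl}-3-(2-hydroxyphenyl)prop-2-en-1-one | C=C(C)[C@@H](CC=C(C)C)Cc1c(O)ccc(C(=O)/C=C/c2ccccc2O)c1O | target

**Step count**

Total: 9 steps. Longest linear sequence: 7 steps (1, 2, 4, 5, 6, 8, 9) from resorcinol.

**Steps most likely to fail, with fallbacks**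

Step 4 (key step). What may go wrong: incomplete enantiotopic discrimination in the deprotonation, competing allylic metalation at C3″, or a sluggish 1,2-shift that lets the boronate revert; each would lower the enantiomeric purity or the conversion. The fallback uses known chemistry, sets out from 2 and comes back at 13. It makes the stereocentre by auxiliary-controlled enolate alkylation and attaches the finished side chain as an electrophile. (R)-4-Benzyl-1,3-oxazolidin-2-one is N-acylated with 3-methylbut-2-enoyl chloride (n-BuLi, THF, −78 °C) to give (4R)-4-benzyl-3-(3-methylbut-2-enoyl)-1,3-oxazolidin-2-one F1. Its sodium dienolate (NaHMDS, THF, −78 °C) should be alkylated by prenyl bromide at the α-carbon, anti to the benzyl group and with deconjugation, to give (4R)-4-benzyl-3-[(2R)-5-methyl-2-(prop-1-en-2-yl)hex-4-enoyl]-1,3-oxazolidin-2-one F2. Reduction with LiBH4 (Et2O, 1 equiv H2O, 0 °C) should give (2R)-5-methyl-2-(prop-1-en-2-yl)hex-4-en-1-ol F3, which I2/PPh3/imidazole (CH2Cl2, 0 °C) converts into (2R)-1-iodo-5-methyl-2-(prop-1-en-2-yl)hex-4-ene F4. Aryllithium 3, generated from 2 as in step 2, is then alkylated with F4 (cat. CuI, THF/DMPU, −78 °C to rt) to give 13.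

Step 6. What may go wrong: metalation at the benzylic C1″H2 between the two OMOM groups or at an allylic methyl group instead of the ring, or proton transfer from the Weinreb amide to 14, so that little ketone forms. The fallback sets out from 13 and comes back at 16. It brings in the acyl carbon by electrophilic substitution of the free resorcinol instead of through an aryl anion. Brief acid methanolysis of 13 (cat. HCl, MeOH, rt) should give 2-[(2S)-5-methyl-2-(prop-1-en-2-yl)hex-4-en-1-yl]benzene-1,3-diol F5. Magnesium-mediated ortho-formylation (MgCl2, Et3N, paraformaldehyde, MeCN, reflux), for which the two free ortho positions are equivalent, should give 2,4-dihydroxy-3-[(2S)-5-methyl-2-(prop-1-en-2-yl)hex-4-en-1-yl]benzaldehyde F6. Protection with MOMCl/NaH (DMF, 0 °C) gives 2,4-bis(methoxymethoxy)-3-[(2S)-5-methyl-2-(prop-1-en-2-yl)hex-4-en-1-yl]benzaldehyde F7, and MeMgBr (THF, 0 °C) gives 1-{2,4-bis(methoxymethoxy)-3-[(2S)-5-methyl-2-(prop-1-en-2-yl)hex-4-en-1-yl]phenyl}ethan-1-ol F8. Dess–Martin oxidation (NaHCO3, CH2Cl2) returns 16.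

Step 9. What may go wrong: the acid needed to cleave three MOM ethers may also trigger ring closure of the liberated polyphenolic chalcone (flavanone formation through O2′, or addition of a phenol to the protonated isopropenyl or prenyl alkene). It may also isomerise the isopropenyl group, which would erase C2″. The fallback sets out from 16 and comes back at 21. It unmasks the phenols before the enone exists. The two MOM groups of 16, both activated by the ortho/para carbonyl, are removed by short, mild acid treatment (cat. HCl, MeOH, rt) to give 1-{2,4-dihydroxy-3-[(2S)-5-methyl-2-(prop-1-en-2-yl)hex-4-en-1-yl]phenyl}ethan-1-one F9. F9 is then condensed with unprotected salicylaldehyde 17 as the phenoxides (60% aq. KOH, EtOH, rt, prolonged reaction), followed by cold acidification to pH 5, to give 21 directly.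

**Further compounds**

F1 | step 4 | (4R)-4-benzyl-3-(3-methylbut-2-enoyl)-1,3-oxazolidin-2-one | CC(C)=CC(=O)N1C(=O)OC[C@H]1Cc1ccccc1
F2 | step 4 | (4R)-4-benzyl-3-[(2R)-5-methyl-2-(prop-1-en-2-yl)hex-4-enoyl]-1,3-oxazolidin-2-one | C=C(C)[C@@H](CC=C(C)C)C(=O)N1C(=O)OC[C@H]1Cc1ccccc1
F3 | step 4 | (2R)-5-methyl-2-(prop-1-en-2-yl)hex-4-en-1-ol, (R)-lavandulol | C=C(C)[C@@H](CC=C(C)C)CO
F4 | step 4 | (2R)-1-iodo-5-methyl-2-(prop-1-en-2-yl)hex-4-ene | C=C(C)[C@@H](CC=C(C)C)CI
F5 | step 6 | 2-[(2S)-5-methyl-2-(prop-1-en-2-yl)hex-4-en-1-yl]benzene-1,3-diol | C=C(C)[C@@H](CC=C(C)C)Cc1c(O)cccc1O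
F6 | step 6 | 2,4-dihydroxy-3-[(2S)-5-methyl-2-(prop-1-en-2-yl)hex-4-en-1-yl]benzaldehyde | C=C(C)[C@@H](CC=C(C)C)Cc1c(O)ccc(C=O)c1O
F7 | step 6 | 2,4-bis(methoxymethoxy)-3-[(2S)-5-methyl-2-(prop-1-en-2-yl)hex-4-en-1-yl]benzaldehyde | C=C(C)[C@@H](CC=C(C)C)Cc1c(OCOC)ccc(C=O)c1OCOC
F8 | step 6 | 1-{2,4-bis(methoxymethoxy)-3-[(2S)-5-methyl-2-(prop-1-en-2-yl)hex-4-en-1-yl]phenyl}ethan-1-ol (either configuration at the carbinol carbon) | C=C(C)[C@@H](CC=C(C)C)Cc1c(OCOC)ccc(C(C)O)c1OCOC
F9 | step 9 | 1-{2,4-dihydroxy-3-[(2S)-5-methyl-2-(prop-1-en-2-yl)hex-4-en-1-yl]phenyl}ethan-1-one | C=C(C)[C@@H](CC=C(C)C)Cc1c(O)ccc(C(C)=O)c1O
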